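**Retrosynthetic overview**
1. Target 23 comes from alcohol 22 by acylation of O8. Alcohol 22 comes from the Z,Z-dienol 20 by the key step, in which all four oxirane C–O bonds are made in one flask from the C8 carbinol.
2. Dienol 20 comes from triene 19 by ring-closing metathesis at C1=C10, which forms the ten-membered carbocycle.
3. Triene 19 comes from alkenyl triflate 10 and Z-enal 17 by C6–C7 coupling, and the resulting C6 alkoxide closes the butenolide.
4. Triflate 10 takes its tetrasubstituted olefin geometry from a sacrificial 2,5-dihydrofuran 7 (glyoxylate-ene, oxa-Michael/Dieckmann, triflation), which is opened by C–O exchange at C13. Enal 17 comes from carbocupration of propyne.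
5. Ring order: dihydrofuran (made, then opened), butenolide, carbocycle, two oxiranes.

**Assumption:** the SMILES is read literally. Both oxiranes are cis-fused to the ten-membered ring (C9/C2 cis and C3/C6 cis), so they derive from Z olefins, and O6, O8 and both oxirane oxygens lie on one face.

**Numbering:** germacrane numbers are used throughout. C1–C10 is the ring, C11–C13 the lactone side, C14 the methyl on C10, and C15 the methyl on C4.

**Step 1**
Reactants: 1 ethyl glyoxylate; 2 isobutene
Product: 3 ethyl (2R)-2-hydroxy-4-methylpent-4-enoate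
Conditions: (R)-BINOL (10 mol %), TiCl2(OiPr)2 (10 mol %), 4 Å MS, CH2Cl2, −30 °C
Reagents that add atoms: none
Why: Mikami catalytic asymmetric glyoxylate-ene reaction, in which the BINOL–titanium Lewis acid shields one aldehyde face in the six-membered ene transition state and sets C8 as R.

**Step 2**
Reactants: 3 ethyl (2R)-2-hydroxy-4-methylpent-4-enoate; 4 ethyl acrylate
Product: 6 ethyl (5R)-5-(2-methylprop-2-enyl)-4-oxooxolane-3-carboxylate, via oxa-Michael diester 5 (not isolated)
Conditions: NaH (1.1 equiv), THF, 0 °C; 4, 0 to 23 °C; aq HCl quench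
Reagents that add atoms: none
Why: Oxa-Michael addition followed by Dieckmann condensation (the standard route to 4-oxooxolane-3-carboxylates); C8 is untouched because the product rests as its β-keto ester enolate, and matched ethyl esters avoid ester scrambling.

**Step 3**
Reactants: 6 ethyl (5R)-5-(2-methylprop-2-enyl)-4-oxooxolane-3-carboxylate
Product: 7 ethyl (5R)-5-(2-methylprop-2-enyl)-4-(trifluoromethylsulfonyloxy)-2,5-dihydrofuran-3-carboxylate
Conditions: Tf2O (1.2 equiv), iPr2NEt (1.5 equiv), CH2Cl2, −78 °C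
Reagents that add atoms: triflic anhydride O=S(=O)(OS(=O)(=O)C(F)(F)F)C(F)(F)F
Why: Enol triflation of a β-keto ester on its more acidic C11 side; the ring locks OTf cis to the ester and C8 cis to C13.

**Step 4**
Reactants: 7 ethyl (5R)-5-(2-methylprop-2-enyl)-4-(trifluoromethylsulfonyloxy)-2,5-dihydrofuran-3-carboxylate
Product: 10 ethyl (2Z,4R)-2-(acetoxymethyl)-4-hydroxy-6-methyl-3-(trifluoromethylsulfonyloxy)hepta-2,6-dienoate, via iodo silyl ether 8 (not isolated), via acetoxy silyl ether 9 (not isolated)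
Conditions: Me3SiI (1.2 equiv), 2,6-di-tert-butylpyridine (0.2 equiv), CH2Cl2, −40 to 0 °C; AgOAc (1.5 equiv), MeCN, 0 °C; aq citric acid work-up
Reagents that add atoms: iodotrimethylsilane C[Si](C)(C)[I] (its atoms stay only in 8 and 9); silver acetate CC(=O)[O-].[Ag+]
Why: Silyl iodide ether cleavage, in which O8 is silylated and iodide opens the oxonium ion by SN2 at the primary allylic C13, so the C8–O bond (R) and the ring-derived olefin geometry are kept; silver-assisted SN2 with acetate then makes the C13–OAc bond.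

**Step 5**
Reactants: 11 but-3-enylmagnesium bromide; 12 propyne
Product: 15 (1Z)-1-iodo-2-methylhexa-1,5-diene, via but-3-enylcopper 13 (not isolated), via alkenylcopper 14 (not isolated)
Conditions: CuBr·SMe2 (1.0 equiv), Et2O/Me2S, −45 °C; 12 (excess), −25 °C; I2, −50 to 0 °C
Reagents that add atoms: copper bromide dimethyl sulfide complex CSC.[Cu]Br (Cu only in 13 and 14); iodine [I][I]
Why: Normant carbocupration adds the alkyl group and copper syn across propyne (alkyl to the methyl-bearing carbon), and iodinolysis with retention gives the Z C4=C5 olefin with C3 cis to iodine.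

**Step 6**
Reactants: 15 (1Z)-1-iodo-2-methylhexa-1,5-diene
Product: 17 (2Z)-3-methylhepta-2,6-dienal, via alkenyllithium 16 (not isolated)
Conditions: t-BuLi (2.0 equiv), Et2O, −78 °C; DMF, −78 to 0 °C; water; used at once
Reagents that add atoms: tert-butyllithium [Li]C(C)(C)C (Li only in 16); N,N-dimethylformamide CN(C)C=O
Why: Lithium–iodine exchange and Bouveault formylation both proceed with retention at the sp2 carbon, so the Z geometry is carried into the enal that supplies C6.

**Step 7**
Reactants: 10 ethyl (2Z,4R)-2-(acetoxymethyl)-4-hydroxy-6-methyl-3-(trifluoromethylsulfonyloxy)hepta-2,6-dienoate; 17 (2Z)-3-methylhepta-2,6-dienal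
Product: 19 [(5S)-4-[(1R)-1-hydroxy-3-methylbut-3-enyl]-5-[(1Z)-2-methylhexa-1,5-dienyl]-2-oxo-2,5-dihydrofuran-3-yl]methyl acetate, via open-chain hydroxy ester 18 (not isolated)
Conditions: CrCl2 (4 equiv), (R)-N-[2-(4-isopropyl-4,5-dihydro-1,3-oxazol-2-yl)-6-methoxyphenyl]methanesulfonamide (4.4 equiv, recovered), Et3N (4.4 equiv), NiCl2 (5 mol %), THF, 23 °C; PPTS (cat.), CH2Cl2
Reagents that add atoms: none
Why: Nozaki–Hiyama–Kishi alkenylation, in which zerovalent nickel inserts into the activated C7–OTf bond with retention, the alkenyl trivalent chromium species adds 1,2 to the enal, and the alkoxide held cis to the ester lactonises; C6 is set by Re-face attack imposed by the chiral chromium sulfonamide complex (ligand antipode assigned by analogy, not from a recalled precedent) and reinforced by A(1,3) control from C8 (H8 in the olefin plane, enal chain on the face of the small OH).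

**Step 8**
Reactants: 19 [(5S)-4-[(1R)-1-hydroxy-3-methylbut-3-enyl]-5-[(1Z)-2-methylhexa-1,5-dienyl]-2-oxo-2,5-dihydrofuran-3-yl]methyl acetate
Product: 20 (6S,8R,1(10)Z,4Z)-13-acetoxy-8-hydroxygermacra-1(10),4,7(11)-trien-12,6-olide
Conditions: second-generation Hoveyda–Grubbs catalyst RuCl2(=CH-C6H4-2-OiPr)(SIMes) (10 mol %, slow addition), 1,4-benzoquinone (20 mol %), toluene (1 mM), 80 °C, argon sparge
Reagents that add atoms: none
Why: Ring-closing metathesis, in which the catalyst loads on the only monosubstituted olefin (C1) and closes onto the 1,1-disubstituted C10 olefin; the hindered C4=C5 olefin next to the acyloxy carbon C6 and the butenolide olefin are spectators, and the ten-membered ring takes the new trisubstituted olefin as the less strained Z isomer.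

**Step 9**
Reactants: 20 (6S,8R,1(10)Z,4Z)-13-acetoxy-8-hydroxygermacra-1(10),4,7(11)-trien-12,6-olide
Product: 22 (1R,4S,5R,6R,8R,10S)-13-acetoxy-1,10:4,5-diepoxy-8-hydroxygermacr-7(11)-en-12,6-olide, via 1,10-monoepoxide 21 (not isolated)
Conditions: VO(acac)2 (10 mol %), t-BuOOH (3 equiv, decane), 2,6-lutidine (0.3 equiv), 4 Å MS, toluene, 0 to 25 °C
Reagents that add atoms: tert-butyl hydroperoxide CC(C)(C)OO
Why: Proposed new method: a single carbinol-anchored vanadium peroxide is asked to epoxidise two ring olefins in turn, which has not been shown for a medium-ring dienol; 20 binds to pentavalent vanadium as the O8 alkoxide, t-BuOOH binds to the same metal, and oxygen passes intramolecularly first to the homoallylic C1=C10 olefin (O8 gauche to C10) and, after reloading with t-BuOOH, across the ring to the bishomoallylic C4=C5 olefin, whose inner face is estimated from a hand-built model to lie about 3 Å from O8 once C7 is a ring corner and H8 eclipses C7=C11 to relieve A(1,3) strain; unbound t-BuOOH does not touch trisubstituted olefins and the electron-poor butenolide olefin is inert, so both oxygens arrive on the O8 face and C1 (R), C10 (S), C4 (S) and C5 (R) are set all-cis to O8 and O6, whereas a free peracid would attack C4=C5 from the outer face; the closest known reaction types are the vanadium-catalysed hydroxyl-directed epoxidations of homoallylic and of bishomoallylic alcohols, each so far used for one olefin per carbinol.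

**Step 10**
Reactants: 22 (1R,4S,5R,6R,8R,10S)-13-acetoxy-1,10:4,5-diepoxy-8-hydroxygermacr-7(11)-en-12,6-olide
Product: 23 (1R,4S,5R,6R,8R,10S)-13-acetoxy-1,10:4,5-diepoxy-8-(2-methylprop-2-enoyloxy)germacr-7(11)-en-12,6-olide
Conditions: methacrylic anhydride (3 equiv), DMAP (0.2 equiv), pyridine (4 equiv), CH2Cl2, 0 °C
Reagents that add atoms: methacrylic anhydride C=C(C)C(=O)OC(=O)C(C)=C
Why: DMAP-catalysed acylation of the secondary alcohol with retention at C8; the weak base and low temperature spare the base-labile γ-H/13-acetoxy butenolide and both oxiranes.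

**Compound list**
1 | ethyl glyoxylate | CCOC(=O)C=O | starting material
2 | isobutene | CC(C)=C | starting material
3 | ethyl (2R)-2-hydroxy-4-methylpent-4-enoate | CCOC(=O)[C@H](O)CC(C)=C | intermediate
4 | ethyl acrylate | C=CC(=O)OCC | starting material
5 | ethyl (2R)-2-(3-ethoxy-3-oxopropoxy)-4-methylpent-4-enoate (oxa-Michael diester, not isolated) | CCOC(=O)CCO[C@H](CC(C)=C)C(=O)OCC | intermediate
6 | ethyl (5R)-5-(2-methylprop-2-enyl)-4-oxooxolane-3-carboxylate (C3 epimers and enol) | CCOC(=O)C1CO[C@H](CC(C)=C)C1=O | intermediate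
7 | ethyl (5R)-5-(2-methylprop-2-enyl)-4-(trifluoromethylsulfonyloxy)-2,5-dihydrofuran-3-carboxylate | CCOC(=O)C1=C(OS(=O)(=O)C(F)(F)F)[C@@H](CC(C)=C)OC1 | intermediate
8 | ethyl (2E,4R)-2-(iodomethyl)-6-methyl-3-(trifluoromethylsulfonyloxy)-4-(trimethylsilyloxy)hepta-2,6-dienoate (OTf cis to the ester, not isolated) | CCOC(=O)/C(C[I])=C(\OS(=O)(=O)C(F)(F)F)[C@H](O[Si](C)(C)C)CC(C)=C | intermediate
9 | ethyl (2Z,4R)-2-(acetoxymethyl)-6-methyl-3-(trifluoromethylsulfonyloxy)-4-(trimethylsilyloxy)hepta-2,6-dienoate (not isolated) | CCOC(=O)/C(COC(C)=O)=C(\OS(=O)(=O)C(F)(F)F)[C@H](O[Si](C)(C)C)CC(C)=C | intermediate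
10 | ethyl (2Z,4R)-2-(acetoxymethyl)-4-hydroxy-6-methyl-3-(trifluoromethylsulfonyloxy)hepta-2,6-dienoate | CCOC(=O)/C(COC(C)=O)=C(\OS(=O)(=O)C(F)(F)F)[C@H](O)CC(C)=C | intermediate
11 | but-3-enylmagnesium bromide | C=CCC[Mg]Br | starting material
12 | propyne | CC#C | starting material
13 | but-3-enylcopper (not isolated) | C=CCC[Cu] | intermediate
14 | [(1Z)-2-methylhexa-1,5-dienyl]copper (not isolated) | C=CCC/C(C)=C\[Cu] | intermediate
15 | (1Z)-1-iodo-2-methylhexa-1,5-diene | C=CCC/C(C)=C\[I] | intermediate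
16 | [(1Z)-2-methylhexa-1,5-dienyl]lithium (not isolated) | C=CCC/C(C)=C\[Li] | intermediate
17 | (2Z)-3-methylhepta-2,6-dienal | C=CCC/C(C)=C\C=O | intermediate
18 | ethyl (2Z,4R)-2-(acetoxymethyl)-4-hydroxy-3-[(1S,2Z)-1-hydroxy-3-methylhepta-2,6-dienyl]-6-methylhepta-2,6-dienoate (drawn as the free alcohol, present as its trivalent chromium alkoxide, not isolated) | CCOC(=O)/C(COC(C)=O)=C(\[C@@H](O)/C=C(/C)CCC=C)[C@H](O)CC(C)=C | intermediate
19 | [(5S)-4-[(1R)-1-hydroxy-3-methylbut-3-enyl]-5-[(1Z)-2-methylhexa-1,5-dienyl]-2-oxo-2,5-dihydrofuran-3-yl]methyl acetate | O[C@H](CC(C)=C)C1=C(COC(C)=O)C(=O)O[C@H]1/C=C(/C)CCC=C | intermediate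
20 | (6S,8R,1(10)Z,4Z)-13-acetoxy-8-hydroxygermacra-1(10),4,7(11)-trien-12,6-olide | O[C@@H]1C/C(C)=C\CC/C(C)=C\[C@@H]2OC(=O)C(COC(C)=O)=C21 | intermediate
21 | (1R,6S,8R,10S,4Z)-13-acetoxy-1,10-epoxy-8-hydroxygermacra-4,7(11)-dien-12,6-olide (not isolated) | O[C@@H]1C[C@]2(C)O[C@@H]2CC/C(C)=C\[C@@H]2OC(=O)C(COC(C)=O)=C21 | intermediate
22 | (1R,4S,5R,6R,8R,10S)-13-acetoxy-1,10:4,5-diepoxy-8-hydroxygermacr-7(11)-en-12,6-olide | O[C@@H]1C[C@]2(C)O[C@@H]2CC[C@]2(C)O[C@@H]2[C@@H]2OC(=O)C(COC(C)=O)=C21 | intermediate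
23 | (1R,4S,5R,6R,8R,10S)-13-acetoxy-1,10:4,5-diepoxy-8-(2-methylprop-2-enoyloxy)germacr-7(11)-en-12,6-olide (CNP0212980.1) | C=C(C)C(=O)O[C@@H]1C[C@]2(C)O[C@@H]2CC[C@]2(C)O[C@@H]2[C@@H]2OC(=O)C(COC(C)=O)=C21 | target

**Total step count:** 10. **Longest linear sequence:** 8 steps (1, 2, 3, 4, 7, 8, 9, 10).

**Three steps most likely to fail**

**Step 9 (the proposed new step).**
- Risks: the second, transannular oxygen transfer may stall at 21, or the Lewis-acidic vanadium may open an oxirane.
- Fallback from 20 back to 23, using known chemistry only: VO(acac)2 with 1.1 equiv of t-BuOOH performs the ordinary homoallylic directed epoxidation to 21.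
- Methacrylic anhydride/DMAP then gives the monoepoxide methacrylate F10.
- N-bromosuccinimide in aqueous THF forms the bromonium ion on the exposed outer face of C4=C5, and water opens it at the tertiary C4 from the inner face to give the bromohydrin F11.
- Ag2O closes the C4 alkoxide onto C5 with inversion. This places the oxirane oxygen on the inner face and gives 23 directly.

**Step 8 (ring-closing metathesis).**
- Risks: dimerisation, E olefin, or truncation to a cyclohexene through C4=C5.
- Fallback from 7 and 17 back to 20: the ring is closed on a rigid template instead of on the free chain.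
- The cyclic triflate 7 is coupled with 17 under the conditions of step 7 to give the bicyclic furofuranone F6, which holds both olefin chains on one face.
- Metathesis then gives the bridged tricycle F7.
- The dihydrofuran is opened afterwards as in step 4 (Me3SiI, then AgOAc, then aqueous acid). This passes through the macrocyclic iodo silyl ether F8 and the macrocyclic acetoxy silyl ether F9 and ends at 20.

**Step 7 (coupling of a tetrasubstituted triflate and control of C6).**
- Risks: slow coupling and a low C6 ratio.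
- Fallback from 15 and 10 back to 22: C6 is controlled by an α-stereocentre in the aldehyde rather than by the ligand.
- Iodide 15 is lithiated as in step 6 and quenched with paraformaldehyde to give (2Z)-3-methylhepta-2,6-dien-1-ol F1.
- Sharpless asymmetric epoxidation (Ti(OiPr)4, D-(−)-diethyl tartrate, t-BuOOH) gives the cis-epoxy alcohol F2, and Parikh–Doering oxidation gives the epoxy aldehyde F3.
- Nozaki–Hiyama–Kishi coupling of F3 with 10 follows Felkin–Anh control, with attack anti to the oxirane C–O bond. It gives the erythro epoxy butenolide F4.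
- Metathesis gives the 4,5-epoxy macrocycle F5, and a single VO(acac)2/t-BuOOH homoallylic directed epoxidation gives 22.

**Further compounds**
F1 | step 7 | (2Z)-3-methylhepta-2,6-dien-1-ol | C=CCC/C(C)=C\CO
F2 | step 7 | [(2R,3S)-3-(but-3-enyl)-3-methyloxiran-2-yl]methanol | C=CCC[C@]1(C)O[C@@H]1CO
F3 | step 7 | (2S,3S)-3-(but-3-enyl)-3-methyloxirane-2-carbaldehyde | C=CCC[C@]1(C)O[C@@H]1C=O
F4 | step 7 | [(5R)-5-[(2R,3S)-3-(but-3-enyl)-3-methyloxiran-2-yl]-4-[(1R)-1-hydroxy-3-methylbut-3-enyl]-2-oxo-2,5-dihydrofuran-3-yl]methyl acetate | O[C@H](CC(C)=C)C1=C(COC(C)=O)C(=O)O[C@H]1[C@H]1O[C@@]1(C)CCC=C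
F5 | step 7 | (4S,5R,6R,8R,1(10)Z)-13-acetoxy-4,5-epoxy-8-hydroxygermacra-1(10),7(11)-dien-12,6-olide | O[C@@H]1C/C(C)=C\CC[C@]2(C)O[C@@H]2[C@@H]2OC(=O)C(COC(C)=O)=C21
F6 | step 8 | (3S,4R)-3-[(1Z)-2-methylhexa-1,5-dienyl]-4-(2-methylprop-2-enyl)-4,6-dihydro-1H,3H-furo[3,4-c]furan-1-one | C=C(C)C[C@H]1OCC2=C1[C@H](/C=C(/C)CCC=C)OC2=O
F7 | step 8 | (6S,8R,1(10)Z,4Z)-8,13-epoxygermacra-1(10),4,7(11)-trien-12,6-olide | O1[C@@H]2C/C(C)=C\CC/C(C)=C\[C@@H]3OC(=O)C(C1)=C32
F8 | step 8 | (6S,8R,1(10)Z,4Z)-13-iodo-8-(trimethylsilyloxy)germacra-1(10),4,7(11)-trien-12,6-olide | C[Si](C)(C)O[C@@H]1C/C(C)=C\CC/C(C)=C\[C@@H]2OC(=O)C(C[I])=C21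
F9 | step 8 | (6S,8R,1(10)Z,4Z)-13-acetoxy-8-(trimethylsilyloxy)germacra-1(10),4,7(11)-trien-12,6-olide | C[Si](C)(C)O[C@@H]1C/C(C)=C\CC/C(C)=C\[C@@H]2OC(=O)C(COC(C)=O)=C21
F10 | step 9 | (1R,6S,8R,10S,4Z)-13-acetoxy-1,10-epoxy-8-(2-methylprop-2-enoyloxy)germacra-4,7(11)-dien-12,6-olide | C=C(C)C(=O)O[C@@H]1C[C@]2(C)O[C@@H]2CC/C(C)=C\[C@@H]2OC(=O)C(COC(C)=O)=C21
F11 | step 9 | 13-acetoxy-5-bromo-1,10-epoxy-4-hydroxy-8-(2-methylprop-2-enoyloxy)germacr-7(11)-en-12,6-olide (4-OH on the face of O6 and O8, 5-Br on the opposite face) | C=C(C)C(=O)O[C@@H]1C[C@]2(C)O[C@@H]2CC[C@](C)(O)[C@@H](Br)[C@@H]2OC(=O)C(COC(C)=O)=C21
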